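**Retrosynthetic overview**
1. Target 22 ⇒ bis-MOM biaryl 21 by removal of both MOM ethers.
2. 21 ⇒ biaryl bond by Negishi coupling of two C17 halves: the arylzinc from (S)-curcuphenol MOM ether 10 (MOM-directed metalation at its only free ortho carbon) and aryl chloride 18.
3. 10 and 18 ⇒ (S)-3-arylbut-1-enes 7 and 16 plus 1-bromo-2-methylprop-1-ene (9-BBN hydroboration, B-alkyl Suzuki); 7 and 16 ⇒ styrenes 5 and 15 plus ethylene by nickel-catalysed asymmetric hydrovinylation, which sets each (S) centre.
4. Styrenes ⇒ m-cresol by ortho-formylation, MOM protection and Wittig methylenation; the ring A series starts with para-chlorination of m-cresol.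
5. No ring is built: both benzene rings come intact from m-cresol (ring B half in steps 1–5, ring A half in steps 6–11) and are joined in step 12.

Assumption 1: the biaryl axis is not specified in the SMILES, so only the two (S) benzylic centres are controlled.
Assumption 2: the (Ra,Sc,Sc) phosphoramidite is taken, from recalled styrene precedent, to give the (S)-3-arylbut-1-ene; if the first run shows the (R) sense, the mirror-image ligand is used in steps 4 and 10.

**Ring B half**

Step 1
Reactants: 1 3-methylphenol (m-cresol)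
Product: 3 2-hydroxy-4-methylbenzaldehyde, via salicyl alcohol magnesium salt 2 (not isolated)
Conditions: MgCl2, Et3N, (CH2O)n, MeCN, reflux; aq. HCl work-up
Reagents that add atoms: paraformaldehyde (as formaldehyde), C=O
Why: Magnesium-mediated ortho-formylation (Casnati–Skattebøl), in which the magnesium phenoxide hydroxymethylates the less hindered ortho carbon (para to the methyl) and a second formaldehyde oxidises the benzylic alkoxide to the aldehyde.

Step 2
Reactants: 3 2-hydroxy-4-methylbenzaldehyde
Product: 4 2-(methoxymethoxy)-4-methylbenzaldehyde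
Conditions: MOMCl, iPr2NEt, CH2Cl2, 0 °C → rt
Reagents that add atoms: chloromethyl methyl ether, COCCl
Why: O-alkylation of the phenol (MOM protection) removes the acidic proton before the ylide and organometallic steps and installs the later directing group.

Step 3
Reactants: 4 2-(methoxymethoxy)-4-methylbenzaldehyde
Product: 5 1-ethenyl-2-(methoxymethoxy)-4-methylbenzene
Conditions: Ph3PCH3Br, KOtBu, THF, 0 °C → rt
Reagents that add atoms: methyltriphenylphosphonium bromide, C[P+](c1ccccc1)(c1ccccc1)c1ccccc1.[Br-]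
Why: Wittig methylenation of a non-enolisable aryl aldehyde gives the styrene cleanly.

Step 4
Reactants: 5 1-ethenyl-2-(methoxymethoxy)-4-methylbenzene; 6 ethylene
Product: 7 1-[(2S)-but-3-en-2-yl]-2-(methoxymethoxy)-4-methylbenzene
Conditions: [(η3-C3H5)NiBr]2 (1 mol%), (Ra,Sc,Sc)-binaphthol N,N-bis(1-phenylethyl)phosphoramidite (2 mol%), Na[B(3,5-(CF3)2C6H3)4] (2.5 mol%), ethylene (1 atm), CH2Cl2, −70 °C
Reagents that add atoms: none
Why: Nickel-catalysed asymmetric hydrovinylation, in which the cationic divalent nickel hydride adds Markovnikov to the styrene and the chiral phosphoramidite controls the face of ethylene insertion at the η3-benzyl nickel species, setting the benzylic (S) centre before β-hydride elimination.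

Step 5
Reactants: 7 1-[(2S)-but-3-en-2-yl]-2-(methoxymethoxy)-4-methylbenzene; 8 1-bromo-2-methylprop-1-ene
Product: 10 (S)-curcuphenol MOM ether 2-(methoxymethoxy)-4-methyl-1-[(2S)-6-methylhept-5-en-2-yl]benzene, via alkyl-9-BBN borane 9 (not isolated)
Conditions: 9-BBN, THF, 0 °C → rt; then 8 (3 equiv), Pd(dppf)Cl2 (3 mol%), 3 M aq. NaOH, THF, rt → 50 °C
Reagents that add atoms: 9-BBN, B1C2CCCC1CCC2
Why: Anti-Markovnikov hydroboration of the terminal alkene gives borane 9, and B-alkyl Suzuki–Miyaura coupling with the vinyl bromide then completes the 6-methylhept-5-en-2-yl chain, the boron and its bicyclic ring leaving as 9-hydroxy-9-BBN, without touching the stereocentre, which is not alpha to boron.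

**Ring A half**

Step 6
Reactants: 1 3-methylphenol (m-cresol)
Product: 11 4-chloro-3-methylphenol
Conditions: SO2Cl2, Ph2S (cat.), AlCl3 (cat.), CH2Cl2, 0 °C → rt; recrystallise
Reagents that add atoms: sulfuryl chloride, O=S(=O)(Cl)Cl
Why: Electrophilic aromatic chlorination of the phenol goes para to OH (also ortho to methyl), and the sulfide/Lewis acid pair raises the para:ortho ratio.

Step 7
Reactants: 11 4-chloro-3-methylphenol
Product: 13 5-chloro-2-hydroxy-4-methylbenzaldehyde, via chloro salicyl alcohol magnesium salt 12 (not isolated)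
Conditions: MgCl2, Et3N, (CH2O)n, MeCN, reflux; aq. HCl work-up
Reagents that add atoms: paraformaldehyde (as formaldehyde), C=O
Why: The same magnesium-mediated ortho-formylation attacks the unhindered ortho carbon (para to methyl), since the other ortho site is flanked by the methyl group.

Step 8
Reactants: 13 5-chloro-2-hydroxy-4-methylbenzaldehyde
Product: 14 5-chloro-2-(methoxymethoxy)-4-methylbenzaldehyde
Conditions: MOMCl, iPr2NEt, CH2Cl2, 0 °C → rt
Reagents that add atoms: chloromethyl methyl ether, COCCl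
Why: MOM protection by O-alkylation, so that both halves carry the same acid-labile group for one final deprotection.

Step 9
Reactants: 14 5-chloro-2-(methoxymethoxy)-4-methylbenzaldehyde
Product: 15 1-chloro-5-ethenyl-4-(methoxymethoxy)-2-methylbenzene
Conditions: Ph3PCH3Br, KOtBu, THF, 0 °C → rt
Reagents that add atoms: methyltriphenylphosphonium bromide, C[P+](c1ccccc1)(c1ccccc1)c1ccccc1.[Br-]
Why: Wittig methylenation; the aryl chloride and the MOM ether are inert to the ylide.

Step 10
Reactants: 15 1-chloro-5-ethenyl-4-(methoxymethoxy)-2-methylbenzene; 6 ethylene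
Product: 16 1-[(2S)-but-3-en-2-yl]-5-chloro-2-(methoxymethoxy)-4-methylbenzene
Conditions: [(η3-C3H5)NiBr]2 (1 mol%), (Ra,Sc,Sc)-binaphthol N,N-bis(1-phenylethyl)phosphoramidite (2 mol%), Na[B(3,5-(CF3)2C6H3)4] (2.5 mol%), ethylene (1 atm), CH2Cl2, −70 °C
Reagents that add atoms: none
Why: Nickel-catalysed asymmetric hydrovinylation as in step 4 sets the (S) benzylic centre under ligand control, and the aryl chloride is not touched by the divalent nickel hydride catalyst.

Step 11
Reactants: 16 1-[(2S)-but-3-en-2-yl]-5-chloro-2-(methoxymethoxy)-4-methylbenzene; 8 1-bromo-2-methylprop-1-ene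
Product: 18 1-chloro-4-(methoxymethoxy)-2-methyl-5-[(2S)-6-methylhept-5-en-2-yl]benzene, via chloroaryl alkyl-9-BBN borane 17 (not isolated)
Conditions: 9-BBN, THF, 0 °C → rt; then 8 (3 equiv), Pd(dppf)Cl2 (3 mol%), 3 M aq. NaOH, THF, rt → 45 °C
Reagents that add atoms: 9-BBN, B1C2CCCC1CCC2
Why: Hydroboration to borane 17 and B-alkyl Suzuki–Miyaura coupling as in step 5, with boron again leaving as 9-hydroxy-9-BBN, chemoselective because the vinyl bromide (in excess) adds to palladium far faster than the electron-rich ortho-substituted aryl chloride under a dppf catalyst at mild temperature.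

**Union and end game**

Step 12
Reactants: 10 2-(methoxymethoxy)-4-methyl-1-[(2S)-6-methylhept-5-en-2-yl]benzene; 18 1-chloro-4-(methoxymethoxy)-2-methyl-5-[(2S)-6-methylhept-5-en-2-yl]benzene
Product: 21 bis-MOM biaryl 2,4'-bis(methoxymethoxy)-2',6-dimethyl-3,5'-bis[(2S)-6-methylhept-5-en-2-yl]-1,1'-biphenyl, via aryllithium 19 (not isolated), via arylzinc chloride 20 (not isolated)
Conditions: 10 (1.3 equiv), s-BuLi, TMEDA, Et2O, −78 → −10 °C; ZnCl2 (THF), → rt; then 18 (1.0 equiv), Pd2(dba)3 (2 mol%), RuPhos (8 mol%), THF, 65 °C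
Reagents that add atoms: s-BuLi, CCC(C)[Li]; ZnCl2, Cl[Zn]Cl
Why: MOM-directed ortho-metalation with s-BuLi can only occur at the single free ortho carbon (between OMOM and methyl) to give aryllithium 19, ZnCl2 turns it into arylzinc 20, and a Negishi coupling under a zerovalent palladium catalyst with a bulky dialkylbiarylphosphine joins it to the aryl chloride, the lithium and zinc ending in their chloride salts, to give the tri-ortho-substituted biaryl without touching either stereocentre.

Step 13
Reactants: 21 bis-MOM biaryl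
Product: 22 target 2',6-dimethyl-3,5'-bis[(2S)-6-methylhept-5-en-2-yl]-[1,1'-biphenyl]-2,4'-diol
Conditions: TsOH·H2O (0.2 equiv), MeOH/THF, 45 °C
Reagents that add atoms: none
Why: Acid-catalysed transacetalisation to methanol removes both aryl MOM ethers under conditions too mild to hydrate or cyclise the trisubstituted alkenes or to epimerise the benzylic centres.

**Compound list**
1 | 3-methylphenol (m-cresol) | Cc1cccc(O)c1 | starting material
2 | 2-(hydroxymethyl)-5-methylphenol, present as its magnesium salt | Cc1ccc(CO)c(O)c1 | intermediate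
3 | 2-hydroxy-4-methylbenzaldehyde | Cc1ccc(C=O)c(O)c1 | intermediate
4 | 2-(methoxymethoxy)-4-methylbenzaldehyde | Cc1ccc(C=O)c(OCOC)c1 | intermediate
5 | 1-ethenyl-2-(methoxymethoxy)-4-methylbenzene | Cc1ccc(C=C)c(OCOC)c1 | intermediate
6 | ethylene | C=C | starting material
7 | 1-[(2S)-but-3-en-2-yl]-2-(methoxymethoxy)-4-methylbenzene | COCOc1cc(C)ccc1[C@@H](C)C=C | intermediate
8 | 1-bromo-2-methylprop-1-ene | CC(C)=CBr | starting material
9 | 9-{(3S)-3-[2-(methoxymethoxy)-4-methylphenyl]butyl}-9-borabicyclo[3.3.1]nonane | COCOc1cc(C)ccc1[C@@H](C)CCB1C2CCCC1CCC2 | intermediate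
10 | 2-(methoxymethoxy)-4-methyl-1-[(2S)-6-methylhept-5-en-2-yl]benzene ((S)-curcuphenol MOM ether) | COCOc1cc(C)ccc1[C@@H](C)CCC=C(C)C | intermediate
11 | 4-chloro-3-methylphenol | Cc1cc(O)ccc1Cl | intermediate
12 | 4-chloro-2-(hydroxymethyl)-5-methylphenol, present as its magnesium salt | Cc1cc(O)c(CO)cc1Cl | intermediate
13 | 5-chloro-2-hydroxy-4-methylbenzaldehyde | Cc1cc(O)c(C=O)cc1Cl | intermediate
14 | 5-chloro-2-(methoxymethoxy)-4-methylbenzaldehyde | Cc1cc(OCOC)c(C=O)cc1Cl | intermediate
15 | 1-chloro-5-ethenyl-4-(methoxymethoxy)-2-methylbenzene | Cc1cc(OCOC)c(C=C)cc1Cl | intermediate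
16 | 1-[(2S)-but-3-en-2-yl]-5-chloro-2-(methoxymethoxy)-4-methylbenzene | COCOc1cc(C)c(Cl)cc1[C@@H](C)C=C | intermediate
17 | 9-{(3S)-3-[5-chloro-2-(methoxymethoxy)-4-methylphenyl]butyl}-9-borabicyclo[3.3.1]nonane | COCOc1cc(C)c(Cl)cc1[C@@H](C)CCB1C2CCCC1CCC2 | intermediate
18 | 1-chloro-4-(methoxymethoxy)-2-methyl-5-[(2S)-6-methylhept-5-en-2-yl]benzene | COCOc1cc(C)c(Cl)cc1[C@@H](C)CCC=C(C)C | intermediate
19 | {2-(methoxymethoxy)-6-methyl-3-[(2S)-6-methylhept-5-en-2-yl]phenyl}lithium | COCOc1c([Li])c(C)ccc1[C@@H](C)CCC=C(C)C | intermediate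
20 | chloro{2-(methoxymethoxy)-6-methyl-3-[(2S)-6-methylhept-5-en-2-yl]phenyl}zinc | COCOc1c([Zn]Cl)c(C)ccc1[C@@H](C)CCC=C(C)C | intermediate
21 | 2,4'-bis(methoxymethoxy)-2',6-dimethyl-3,5'-bis[(2S)-6-methylhept-5-en-2-yl]-1,1'-biphenyl | COCOc1c(-c2cc([C@@H](C)CCC=C(C)C)c(OCOC)cc2C)c(C)ccc1[C@@H](C)CCC=C(C)C | intermediate
22 | 2',6-dimethyl-3,5'-bis[(2S)-6-methylhept-5-en-2-yl]-[1,1'-biphenyl]-2,4'-diol | CC(C)=CCC[C@H](C)c1cc(-c2c(C)ccc([C@@H](C)CCC=C(C)C)c2O)c(C)cc1O | target

**Step count**
Total steps: 13. Longest linear sequence: 8 (steps 6–11, 12, 13); the other branch is 7 (steps 1–5, 12, 13).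

**Three steps most likely to fail, each with a fallback**

Step 4. The two oxygen atoms of the ortho-OMOM group may bind the cationic nickel hydride and stall it, or the product may isomerise to the conjugated 2-arylbut-2-ene. The fallback sets out from styrene 5. Copper hydride-catalysed Markovnikov hydroboration (CuCl, NaOtBu, a chiral bisphosphine such as DTBM-Segphos in the antipode that gives the (R) boronate, HBpin, toluene, rt) gives 2-{(1R)-1-[2-(methoxymethoxy)-4-methylphenyl]ethyl}-4,4,5,5-tetramethyl-1,3,2-dioxaborolane F1. Zweifel olefination (CH2=CHMgBr, THF; then iodine, MeOH, −78 °C; then NaOMe) moves the benzylic carbon from boron to the vinyl carbon with retention, and the route is rejoined at 7.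

Step 11. Palladium may insert into the aryl chloride of 17, or the coupling may be slow and give oligomers. The fallback sets out from 16 and keeps palladium away from the chloride. Hydroboration with 9-BBN (through 17) and oxidation with NaOH/H2O2 gives (3S)-3-[5-chloro-2-(methoxymethoxy)-4-methylphenyl]butan-1-ol F2. Appel iodination (iodine, PPh3, imidazole, CH2Cl2) gives 1-chloro-5-[(2S)-4-iodobutan-2-yl]-4-(methoxymethoxy)-2-methylbenzene F3. Copper-catalysed sp3–sp2 coupling with 2-methylprop-1-enylmagnesium bromide (made from 8 and magnesium; Li2CuCl4 cat., THF, −20 → 0 °C) rejoins the route at 18.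

Step 12. The doubly ortho-substituted arylzinc 20 may transmetalate too slowly to the arylpalladium chloride formed from the electron-rich chloride 18. The fallback reverses the polarity and isolates both partners. From 10, the same lithiation (through 19) quenched with 1,2-diiodoethane gives 2-iodo-3-(methoxymethoxy)-1-methyl-4-[(2S)-6-methylhept-5-en-2-yl]benzene F4. From 18, Miyaura borylation (B2pin2, Pd2(dba)3, XPhos, KOAc, dioxane, 100 °C) gives 2-{4-(methoxymethoxy)-2-methyl-5-[(2S)-6-methylhept-5-en-2-yl]phenyl}-4,4,5,5-tetramethyl-1,3,2-dioxaborolane F5. Suzuki–Miyaura coupling of the hindered iodide with the less hindered boronate (Pd(OAc)2, SPhos, K3PO4, toluene/H2O, 90 °C) rejoins the route at 21.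

**Further compounds**
F1 | step 4 | 2-{(1R)-1-[2-(methoxymethoxy)-4-methylphenyl]ethyl}-4,4,5,5-tetramethyl-1,3,2-dioxaborolane | COCOc1cc(C)ccc1[C@@H](C)B1OC(C)(C)C(C)(C)O1
F2 | step 11 | (3S)-3-[5-chloro-2-(methoxymethoxy)-4-methylphenyl]butan-1-ol | COCOc1cc(C)c(Cl)cc1[C@@H](C)CCO
F3 | step 11 | 1-chloro-5-[(2S)-4-iodobutan-2-yl]-4-(methoxymethoxy)-2-methylbenzene | COCOc1cc(C)c(Cl)cc1[C@@H](C)CCI
F4 | step 12 | 2-iodo-3-(methoxymethoxy)-1-methyl-4-[(2S)-6-methylhept-5-en-2-yl]benzene | COCOc1c(I)c(C)ccc1[C@@H](C)CCC=C(C)C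
F5 | step 12 | 2-{4-(methoxymethoxy)-2-methyl-5-[(2S)-6-methylhept-5-en-2-yl]phenyl}-4,4,5,5-tetramethyl-1,3,2-dioxaborolane | COCOc1cc(C)c(B2OC(C)(C)C(C)(C)O2)cc1[C@@H](C)CCC=C(C)C
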